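**Plan**
1. Retrosynthesis (germacranolide numbering: ring C1–C10, lactone O on C6, C11/C12/C13 the methylene-lactone carbons, C14 the formyl carbon, C15 the methyl): remove the C13 methylene and the C14 oxidation level, cut the ring bond C5–C6, then the C8 ester, the C9–C10 bond and the C1=C10 alkene.
2. Enabling feature: C6 is the ring carbon that carries the oxygen of the five-membered butanolide and is bonded to C5 of the ring-cis C4=C5 alkene, so C6 can come from an α-oxy carboxylic acid (as its radical) and C5 from a (Z)-alkenyl iodide.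
3. Forward: the butanolide (O, C6, C7, C11, C12) is built first on a tartrate-derived chain; the C1–C5/C10/C14 arm is joined at C9–C10; the ten-membered ring is closed at C5–C6 by nickel-electrocatalytic decarboxylative alkenylation; methylenation, desilylation and C14 oxidation finish.
4. Stereocenters: C8 from diethyl L-tartrate; C7 by anti-selective cuprate addition next to C8; C9 by chelation-controlled alkenylmagnesium addition; C6 in the ring closure, trans to C7; the ester center from (S)-2-methylbutanoic acid.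
5. Alkene geometry: C4=C5 from syn-carbocupration of propyne (carried as a vinylsilane, returned to the iodide by ipso-iododesilylation); C1=C10 from a Z-selective bromo-Wittig olefination and stereoretentive Br/Li exchange.

Key step: step 23

Remark: C6 is made without stereocontrol in step 6 and carried as both epimers, which is harmless because step 23 passes through the planar C6 radical; SMILES 10–13 leave C6 open and 14–40 show the 6,7-trans epimer. TBS = tert-butyldimethylsilyl, PMB = 4-methoxybenzyl.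

**Route**

Step 1
Reactants: 1 diethyl L-tartrate
Product: 2 diethyl (4R,5R)-2-(4-methoxyphenyl)-1,3-dioxolane-4,5-dicarboxylate
Conditions: 4-MeOC6H4CH(OMe)2, TsOH·H2O (cat.), toluene, 110 °C, MeOH distilled off
Reagents that add atoms: 4-methoxybenzaldehyde dimethyl acetal, COC(OC)c1ccc(OC)cc1
Why: Acid-catalysed transacetalisation ties the two secondary hydroxyls into a five-membered arylidene acetal without touching the stereocenters, and because the diester is C2-symmetric the acetal carbon is not a stereocenter.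

Step 2
Reactants: 2 arylidene acetal diester
Product: 3 (2S,3S)-3-(PMB-oxy)butane-1,2,4-triol
Conditions: LiAlH4, AlCl3, Et2O/CH2Cl2, 0 °C to reflux
Reagents that add atoms: none
Why: LiAlH4 reduces both esters while the chloroalane formed with AlCl3 opens the arylidene acetal reductively (Lewis-acid-assisted hydride cleavage), and since the two acetal oxygens are symmetry-equivalent only one mono-PMB ether can form.

Step 3
Reactants: 3 PMB triol
Product: 4 (2S)-2-[(4S)-2,2-dimethyl-1,3-dioxolan-4-yl]-2-(PMB-oxy)ethanol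
Conditions: Me2C(OMe)2, TsOH·H2O (cat.), acetone, 20 °C
Reagents that add atoms: 2,2-dimethoxypropane, COC(C)(C)OC
Why: Thermodynamically controlled acetonide formation takes the terminal 1,2-diol as the five-membered dioxolane in preference to the six-membered 1,3-dioxane, which leaves free only the primary hydroxyl next to the PMB ether.

Step 4
Reactants: 4 acetonide alcohol
Product: 6 tert-butyl (2E,4S)-enoate carrying the γ-OPMB group and the terminal acetonide, via aldehyde 5 (not isolated)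
Conditions: Dess–Martin periodinane, CH2Cl2, 0 to 20 °C; then Ph3P=CHCO2t-Bu, 20 °C
Reagents that add atoms: tert-butyl (triphenylphosphoranylidene)acetate, CC(C)(C)OC(=O)C=P(c1ccccc1)(c1ccccc1)c1ccccc1
Why: Dess–Martin oxidation gives the epimerisable α-alkoxy aldehyde, which is intercepted in the same flask by the ester-stabilised Wittig ylide, a reagent that gives the E enoate reliably in CH2Cl2.

Step 5
Reactants: 6 enoate
Product: 8 tert-butyl (3R)-3-vinyl ester (C7 set), via silyl ketene acetal 7 (not isolated)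
Conditions: CH2=CHMgBr (4 equiv), CuI (2 equiv), Me3SiCl, THF, −78 to −40 °C; aq. NH4Cl
Reagents that add atoms: vinylmagnesium bromide, C=C[Mg]Br
Why: Me3SiCl-accelerated conjugate addition of the vinylcuprate should follow the modified Felkin–Anh model for γ-alkoxy E-enoates (γ-C–O bond antiperiplanar to the incoming copper, γ-hydrogen eclipsing the alkene), so the vinyl group enters anti to the OPMB group and sets C7 with the configuration of the target.

Step 6
Reactants: 8 vinyl ester
Product: 10 α-hydroxy ester (C6 epimers), via potassium enolate 9 (not isolated)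
Conditions: KN(SiMe3)2, THF, −78 °C; 2-(phenylsulfonyl)-3-phenyloxaziridine, −78 °C; aq. NH4Cl
Reagents that add atoms: 2-(phenylsulfonyl)-3-phenyloxaziridine, O=S(=O)(N1OC1c1ccccc1)c1ccccc1
Why: Kinetic deprotonation to the potassium enolate and electrophilic hydroxylation with the Davis oxaziridine install the C6 oxygen, whose configuration is deliberately left uncontrolled because C6 is later turned into a planar radical.

Step 7
Reactants: 10 α-hydroxy ester
Product: 12 2,5-dihydroxy ester, via bis-boron adduct 11 (not isolated)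
Conditions: 9-BBN-H (3 equiv), THF, 0 to 20 °C; then H2O2, aq. NaOH, 0 °C
Reagents that add atoms: hydrogen peroxide, OO
Why: 9-BBN-H hydroborates the monosubstituted vinyl group, the only alkene present, at its terminus (anti-Markovnikov hydroboration–oxidation), the free hydroxyl merely binding a second borane as a borinate that is cleaved in the oxidative work-up.

Step 8
Reactants: 12 diol ester
Product: 14 γ-lactone tert-butyl ester with the C9/C10 acetonide, via lactol 13 (not isolated)
Conditions: TEMPO (0.2 equiv), PhI(OAc)2 (2.5 equiv), CH2Cl2, 20 °C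
Reagents that add atoms: none
Why: TEMPO/PhI(OAc)2 oxidises the primary alcohol selectively to the aldehyde, which closes onto the C6 hydroxyl as a five-membered lactol that is oxidised further to the γ-lactone (oxidative lactonisation of a 1,4-diol), the secondary α-hydroxy ester and the PMB ether being inert.

Step 9
Reactants: 14 acetonide lactone
Product: 16 C9 aldehyde lactone, via diol 15 (not isolated)
Conditions: H5IO6, EtOAc, 20 °C
Reagents that add atoms: none
Why: Periodic acid hydrolyses the terminal acetonide and cleaves the liberated 1,2-diol in the same flask (Malaprade glycol cleavage), unmasking C9 as the aldehyde under conditions that the PMB ether, tert-butyl ester and lactone tolerate.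

Step 10
Reactants: 17 2-(2-bromoethyl)-1,3-dioxolane; 18 propyne
Product: 22 2-[(3Z)-4-iodo-3-methylbut-3-en-1-yl]-1,3-dioxolane, via Grignard reagent 19 (not isolated), via alkylcopper 20 (not isolated), via alkenylcopper 21 (not isolated)
Conditions: Mg, THF, 25 °C; CuBr·SMe2, Et2O/Me2S, −45 °C; propyne, −25 °C; I2, THF, −50 to 0 °C
Reagents that add atoms: iodine, [I][I]
Why: Normant carbocupration adds the alkyl group and copper syn across propyne with copper on the terminal carbon, and iodinolysis with retention gives the trisubstituted alkenyl iodide with iodine cis to the chain (Z at C4=C5).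

Step 11
Reactants: 22 iodoalkene acetal
Product: 24 2-[(3Z)-3-methyl-4-(trimethylsilyl)but-3-en-1-yl]-1,3-dioxolane, via alkenyllithium 23 (not isolated)
Conditions: t-BuLi (2.1 equiv), Et2O, −78 °C; Me3SiCl, −78 to 20 °C
Reagents that add atoms: chlorotrimethylsilane, C[Si](C)(C)Cl
Why: Iodine–lithium exchange gives a configurationally stable alkenyllithium that is silylated with retention, which masks C5 as a vinylsilane so that the later bromine–lithium exchange at C10 can be carried out without touching C5.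

Step 12
Reactants: 24 vinylsilane acetal
Product: 25 (4Z)-4-methyl-5-(trimethylsilyl)pent-4-enal
Conditions: 1 M HCl, THF, 20 °C
Reagents that add atoms: water, O
Why: Acid-catalysed acetal hydrolysis frees the aldehyde under conditions far too mild to protodesilylate the vinylsilane.

Step 13
Reactants: 25 silyl aldehyde
Product: 26 ethyl (2Z,6Z)-2-bromo-6-methyl-7-(trimethylsilyl)hepta-2,6-dienoate
Conditions: Ph3P=C(Br)CO2Et, CH2Cl2, 20 °C
Reagents that add atoms: ethyl bromo(triphenylphosphoranylidene)acetate, CCOC(=O)C(Br)=P(c1ccccc1)(c1ccccc1)c1ccccc1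
Why: Wittig olefination with the ester-stabilised α-bromo ylide puts the ester trans to the alkyl chain, so that bromine, the later site of C9–C10 bond formation, ends up cis to C2 (Z-2-bromo-enoate; any minor isomer to be removed by chromatography).

Step 14
Reactants: 26 bromo-enoate
Product: 27 (2Z,6Z)-2-bromo-6-methyl-7-(trimethylsilyl)hepta-2,6-dien-1-ol
Conditions: i-Bu2AlH (2.2 equiv), CH2Cl2, −78 °C
Reagents that add atoms: none
Why: i-Bu2AlH reduces the conjugated ester to the allylic alcohol by two 1,2-hydride additions at low temperature, leaving the alkenyl bromide and the vinylsilane untouched.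

Step 15
Reactants: 27 bromo-allylic alcohol
Product: 28 TBS ether of 27 (arm)
Conditions: t-BuMe2SiCl, imidazole, CH2Cl2, 20 °C
Reagents that add atoms: tert-butyldimethylsilyl chloride, CC(C)(C)[Si](C)(C)Cl
Why: Imidazole-mediated silylation of the primary allylic alcohol is routine and gives the ether that will become the C14 silyl ether of the cyclisation substrate.

Step 16
Reactants: 28 alkenyl bromide; 16 aldehyde lactone
Product: 31 (9S)-allylic alcohol with the C9–C10 bond, via alkenyllithium 29 (not isolated), via alkenylmagnesium bromide 30 (not isolated)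
Conditions: 28 (1.3 equiv), t-BuLi (2.6 equiv), Et2O, −78 °C; MgBr2·OEt2, −78 °C; 16 in CH2Cl2, −78 °C; aq. NH4Cl
Reagents that add atoms: none
Why: Bromine–lithium exchange with retention, transmetalation to magnesium and addition to the α-OPMB aldehyde through the five-membered Cram chelate (magnesium bridging the aldehyde and ether oxygens) should deliver the alkenyl group to the face opposite the C7 substituent and give the 8,9-syn (9S) alcohol, the aldehyde reacting far faster at −78 °C than the lactone or the tert-butyl ester.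

Step 17
Reactants: 31 C9 alcohol
Product: 32 C9 TBS ether
Conditions: t-BuMe2SiOTf, 2,6-lutidine, CH2Cl2, −78 to 0 °C
Reagents that add atoms: tert-butyldimethylsilyl trifluoromethanesulfonate, CC(C)(C)[Si](C)(C)OS(=O)(=O)C(F)(F)F
Why: Silylation with the silyl triflate and a hindered pyridine base is the standard way to protect a hindered secondary allylic alcohol.

Step 18
Reactants: 32 PMB ether
Product: 33 C8 alcohol
Conditions: DDQ, CH2Cl2/pH 7 buffer, 0 to 20 °C
Reagents that add atoms: none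
Why: DDQ oxidises the electron-rich benzyl ether by hydride abstraction (oxidative PMB cleavage) and hydrolysis frees only the C8 hydroxyl, the silyl ethers, vinylsilane, ester and lactone being inert.

Step 19
Reactants: 33 C8 alcohol; 34 (S)-2-methylbutanoic acid
Product: 35 C8 (S)-2-methylbutanoate
Conditions: DCC, DMAP, CH2Cl2, 0 to 20 °C
Reagents that add atoms: none
Why: Steglich esterification (carbodiimide activation, DMAP acyl transfer) acylates the C8 hydroxyl with the enantiopure acid, whose α-stereocenter is not exposed to strong base.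

Step 20
Reactants: 35 vinylsilane
Product: 36 (Z)-alkenyl iodide
Conditions: N-iodosuccinimide, (CF3)2CHOH, 0 °C
Reagents that add atoms: N-iodosuccinimide, O=C1CCC(=O)N1I
Why: Electrophilic ipso-iododesilylation (iodonium attack at the silicon-bearing carbon, β-silyl-stabilised cation, loss of silicon) returns the alkenyl iodide with retention of the Z geometry, the vinylsilane being much more nucleophilic than the oxygen-flanked C1=C10 alkene.

Step 21
Reactants: 36 tert-butyl ester
Product: 38 lactone carboxylic acid, via silyl ester 37 (not isolated)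
Conditions: Me3SiOTf, 2,6-lutidine, CH2Cl2, 0 °C; then H2O
Reagents that add atoms: none
Why: Me3SiOTf/2,6-lutidine converts the tert-butyl ester into the trimethylsilyl ester with loss of isobutene (Lewis-acid-mediated tert-butyl cleavage), which aqueous work-up hydrolyses to the acid without cleaving the TBS ethers, the lactone or the secondary ester.

Step 22
Reactants: 38 acid; 39 N-hydroxyphthalimide
Product: 40 N-(acyloxy)phthalimide redox-active ester
Conditions: N,N'-diisopropylcarbodiimide, DMAP (cat.), CH2Cl2, 20 °C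
Reagents that add atoms: none
Why: Carbodiimide coupling with N-hydroxyphthalimide gives the redox-active ester under neutral conditions, and any epimerisation at C6 is irrelevant.

Step 23
Reactants: 40 redox-active ester
Product: 41 ten-membered trans-lactone
Conditions: NiCl2·MeOCH2CH2OMe (NiCl2·glyme, 0.3 equiv), 2,2'-bipyridine (0.35 equiv), n-Bu4NPF6, DMF, undivided cell, Mg anode, reticulated vitreous carbon cathode, constant current, 20 °C; 40 added by syringe pump (final 2 mM)
Reagents that add atoms: none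
Why: Proposed new method: cathodically generated zerovalent nickel (bipyridine-ligated) inserts into the C5–I bond with retention of the Z geometry, while one-electron reduction of the phthalimide ester and loss of CO2 give the lactone α-oxy radical at C6, which is captured by the alkenylnickel to give a trivalent nickel species that reductively eliminates the C5–C6 bond. The closest known reaction type is the intermolecular nickel-electrocatalytic decarboxylative alkenylation of redox-active esters with alkenyl halides; what is new is its use to close a ring. The ten-membered carbocycle is closed by C(sp2)–C(sp3) reductive elimination from an eleven-membered nickelacycle and not by radical attack on an alkene, so no endo/exo competition arises, and the Z-alkene and the rigid lactone already bend the chain towards closure. The new stereocenter C6 arises from a planar radical, so both C6 epimers of 40 converge, and bond formation on the face anti to the bulky C7 substituent should give the trans-fused lactone (H6 and H7 trans). The step needs ring closure to outrun hydrogen-atom abstraction, dimerisation and intermolecular coupling, which slow addition of 40 to a dilute, continuously regenerated catalyst and the tethering of radical and alkenylnickel in one molecule are meant to secure; the esters, silyl ethers and the trisubstituted C1=C10 alkene should be inert to low-valent nickel.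

Step 24
Reactants: 41 macrocyclic lactone
Product: 45 α-methylene lactone, via lithium enolate 42 (not isolated), via Mannich base 43 (not isolated), via ammonium iodide 44 (not isolated)
Conditions: LiN(SiMe3)2 (1.1 equiv), THF, −78 °C; CH2=NMe2+ I−, −78 to 0 °C; MeI, CH2Cl2/MeOH, 20 °C; aq. NaHCO3, CH2Cl2
Reagents that add atoms: N,N-dimethylmethyleneiminium iodide, C=[N+](C)C.[I-]
Why: Kinetic enolisation takes place at the lactone α-methylene group, which is more acidic and far less hindered than the tertiary α-position of the 2-methylbutanoate, and Mannich reaction with Eschenmoser's salt followed by N-methylation and base-induced Hofmann-type elimination gives the exocyclic methylene.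

Step 25
Reactants: 45 bis-silyl ether
Product: 46 C9,C14 diol
Conditions: HF·pyridine, pyridine, THF, 0 to 20 °C
Reagents that add atoms: none
Why: Fluoride cleaves both silyl ethers (Si–F bond formation) under buffered, mildly acidic conditions that avoid acyl migration, lactone opening and conjugate addition to the methylene lactone.

Step 26
Reactants: 46 diol
Product: 47 target CNP0168436.1
Conditions: TEMPO (0.1 equiv), PhI(OAc)2 (1.2 equiv), CH2Cl2, 20 °C
Reagents that add atoms: none
Why: TEMPO/PhI(OAc)2 oxidises the unhindered primary allylic alcohol much faster than the hindered secondary C9 alcohol and stops at the aldehyde, giving the enal whose geometry (formyl trans to C2) was fixed in step 13.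

**Compound list**

1 | diethyl (2R,3R)-2,3-dihydroxybutanedioate (diethyl L-tartrate) | CCOC(=O)[C@H](O)[C@@H](O)C(=O)OCC | starting material
2 | diethyl (4R,5R)-2-(4-methoxyphenyl)-1,3-dioxolane-4,5-dicarboxylate | CCOC(=O)[C@@H]1OC(c2ccc(OC)cc2)O[C@H]1C(=O)OCC | intermediate
3 | (2S,3S)-3-[(4-methoxyphenyl)methoxy]butane-1,2,4-triol | OC[C@H](OCc1ccc(OC)cc1)[C@@H](O)CO | intermediate
4 | (2S)-2-[(4S)-2,2-dimethyl-1,3-dioxolan-4-yl]-2-[(4-methoxyphenyl)methoxy]ethan-1-ol | OC[C@H](OCc1ccc(OC)cc1)[C@@H]1COC(C)(C)O1 | intermediate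
5 | (2R)-2-[(4S)-2,2-dimethyl-1,3-dioxolan-4-yl]-2-[(4-methoxyphenyl)methoxy]acetaldehyde | O=C[C@H](OCc1ccc(OC)cc1)[C@@H]1COC(C)(C)O1 | intermediate (not isolated)
6 | tert-butyl (2E,4S)-4-[(4S)-2,2-dimethyl-1,3-dioxolan-4-yl]-4-[(4-methoxyphenyl)methoxy]but-2-enoate | CC(C)(C)OC(=O)/C=C/[C@H](OCc1ccc(OC)cc1)[C@@H]1COC(C)(C)O1 | intermediate
7 | O-trimethylsilyl ketene acetal of ester 8 (C7 and C8 as in 8) | CC(C)(C)OC(O[Si](C)(C)C)=C[C@H](C=C)[C@H](OCc1ccc(OC)cc1)[C@@H]1COC(C)(C)O1 | intermediate (not isolated)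
8 | tert-butyl (3R)-3-{(S)-[(4S)-2,2-dimethyl-1,3-dioxolan-4-yl][(4-methoxyphenyl)methoxy]methyl}pent-4-enoate | CC(C)(C)OC(=O)C[C@H](C=C)[C@H](OCc1ccc(OC)cc1)[C@@H]1COC(C)(C)O1 | intermediate
9 | potassium enolate of ester 8 | CC(C)(C)OC([O-])=C[C@H](C=C)[C@H](OCc1ccc(OC)cc1)[C@@H]1COC(C)(C)O1.[K+] | intermediate (not isolated)
10 | tert-butyl (2RS,3S)-3-{(S)-[(4S)-2,2-dimethyl-1,3-dioxolan-4-yl][(4-methoxyphenyl)methoxy]methyl}-2-hydroxypent-4-enoate | CC(C)(C)OC(=O)C(O)[C@H](C=C)[C@H](OCc1ccc(OC)cc1)[C@@H]1COC(C)(C)O1 | intermediate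
11 | adduct of 10 with two 9-borabicyclo[3.3.1]nonan-9-yl groups (on C12 and on the C6 oxygen) | CC(C)(C)OC(=O)C(OB1C2CCCC1CCC2)[C@H](CCB1C2CCCC1CCC2)[C@H](OCc1ccc(OC)cc1)[C@@H]1COC(C)(C)O1 | intermediate (not isolated)
12 | tert-butyl (2RS,3S)-3-{(S)-[(4S)-2,2-dimethyl-1,3-dioxolan-4-yl][(4-methoxyphenyl)methoxy]methyl}-2,5-dihydroxypentanoate | CC(C)(C)OC(=O)C(O)[C@H](CCO)[C@H](OCc1ccc(OC)cc1)[C@@H]1COC(C)(C)O1 | intermediate
13 | tert-butyl (3R)-3-{(S)-[(4S)-2,2-dimethyl-1,3-dioxolan-4-yl][(4-methoxyphenyl)methoxy]methyl}-5-hydroxyoxolane-2-carboxylate (lactol, epimers at C2 and C5) | CC1(C)OC[C@H](O1)[C@@H](OCc2ccc(OC)cc2)[C@H]3CC(O)OC3C(=O)OC(C)(C)C | intermediate (not isolated)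
14 | tert-butyl (2S,3R)-3-{(S)-[(4S)-2,2-dimethyl-1,3-dioxolan-4-yl][(4-methoxyphenyl)methoxy]methyl}-5-oxooxolane-2-carboxylate (with its 2R epimer) | CC1(C)OC[C@H](O1)[C@@H](OCc2ccc(OC)cc2)[C@H]3CC(=O)O[C@@H]3C(=O)OC(C)(C)C | intermediate
15 | tert-butyl (2S,3R)-3-{(1S,2S)-2,3-dihydroxy-1-[(4-methoxyphenyl)methoxy]propyl}-5-oxooxolane-2-carboxylate (with its 2R epimer) | OC[C@H](O)[C@@H](OCc1ccc(OC)cc1)[C@H]2CC(=O)O[C@@H]2C(=O)OC(C)(C)C | intermediate (not isolated)
16 | tert-butyl (2S,3R)-3-{(1S)-1-[(4-methoxyphenyl)methoxy]-2-oxoethyl}-5-oxooxolane-2-carboxylate (with its 2R epimer) | O=C[C@@H](OCc1ccc(OC)cc1)[C@H]2CC(=O)O[C@@H]2C(=O)OC(C)(C)C | intermediate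
17 | 2-(2-bromoethyl)-1,3-dioxolane | BrCCC1OCCO1 | starting material
18 | propyne | CC#C | starting material
19 | [2-(1,3-dioxolan-2-yl)ethyl]magnesium bromide | Br[Mg]CCC1OCCO1 | intermediate (not isolated)
20 | [2-(1,3-dioxolan-2-yl)ethyl]copper (as its MgBr2 complex) | [Cu]CCC1OCCO1 | intermediate (not isolated)
21 | [(1Z)-4-(1,3-dioxolan-2-yl)-2-methylbut-1-en-1-yl]copper | [Cu]/C=C(/C)CCC1OCCO1 | intermediate (not isolated)
22 | 2-[(3Z)-4-iodo-3-methylbut-3-en-1-yl]-1,3-dioxolane | I/C=C(/C)CCC1OCCO1 | intermediate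
23 | [(1Z)-4-(1,3-dioxolan-2-yl)-2-methylbut-1-en-1-yl]lithium | [Li]/C=C(/C)CCC1OCCO1 | intermediate (not isolated)
24 | 2-[(3Z)-3-methyl-4-(trimethylsilyl)but-3-en-1-yl]-1,3-dioxolane | C[Si](C)(C)/C=C(/C)CCC1OCCO1 | intermediate
25 | (4Z)-4-methyl-5-(trimethylsilyl)pent-4-enal | C[Si](C)(C)/C=C(/C)CCC=O | intermediate
26 | ethyl (2Z,6Z)-2-bromo-6-methyl-7-(trimethylsilyl)hepta-2,6-dienoate | C[Si](C)(C)/C=C(/C)CC/C=C(/C(=O)OCC)Br | intermediate
27 | (2Z,6Z)-2-bromo-6-methyl-7-(trimethylsilyl)hepta-2,6-dien-1-ol | C[Si](C)(C)/C=C(/C)CC/C=C(/CO)Br | intermediate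
28 | {[(2Z,6Z)-2-bromo-6-methyl-7-(trimethylsilyl)hepta-2,6-dien-1-yl]oxy}(tert-butyl)dimethylsilane | C[Si](C)(C)/C=C(/C)CC/C=C(/CO[Si](C)(C)C(C)(C)C)Br | intermediate
29 | alkenyllithium from 28 (lithium in place of bromine, geometry retained) | C[Si](C)(C)/C=C(/C)CC/C=C(/CO[Si](C)(C)C(C)(C)C)[Li] | intermediate (not isolated)
30 | alkenylmagnesium bromide from 29 (geometry retained) | C[Si](C)(C)/C=C(/C)CC/C=C(/CO[Si](C)(C)C(C)(C)C)[Mg]Br | intermediate (not isolated)
31 | tert-butyl (2S,3R)-3-[(1S,2S,3Z,7Z)-2-hydroxy-1-(PMB-oxy)-3-(TBS-oxymethyl)-7-methyl-8-(trimethylsilyl)octa-3,7-dien-1-yl]-5-oxooxolane-2-carboxylate (with its 2R epimer) | C[Si](C)(C)/C=C(/C)CC/C=C(/CO[Si](C)(C)C(C)(C)C)[C@H](O)[C@@H](OCc1ccc(OC)cc1)[C@H]2CC(=O)O[C@@H]2C(=O)OC(C)(C)C | intermediate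
32 | tert-butyl (2S,3R)-3-[(1S,2S,3Z,7Z)-1-(PMB-oxy)-2-(TBS-oxy)-3-(TBS-oxymethyl)-7-methyl-8-(trimethylsilyl)octa-3,7-dien-1-yl]-5-oxooxolane-2-carboxylate (with its 2R epimer) | C[Si](C)(C)/C=C(/C)CC/C=C(/CO[Si](C)(C)C(C)(C)C)[C@H](O[Si](C)(C)C(C)(C)C)[C@@H](OCc1ccc(OC)cc1)[C@H]2CC(=O)O[C@@H]2C(=O)OC(C)(C)C | intermediate
33 | tert-butyl (2S,3R)-3-[(1S,2S,3Z,7Z)-1-hydroxy-2-(TBS-oxy)-3-(TBS-oxymethyl)-7-methyl-8-(trimethylsilyl)octa-3,7-dien-1-yl]-5-oxooxolane-2-carboxylate (with its 2R epimer) | C[Si](C)(C)/C=C(/C)CC/C=C(/CO[Si](C)(C)C(C)(C)C)[C@H](O[Si](C)(C)C(C)(C)C)[C@@H](O)[C@H]2CC(=O)O[C@@H]2C(=O)OC(C)(C)C | intermediate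
34 | (2S)-2-methylbutanoic acid | CC[C@H](C)C(=O)O | starting material
35 | tert-butyl (2S,3R)-3-[(1S,2S,3Z,7Z)-1-{[(2S)-2-methylbutanoyl]oxy}-2-(TBS-oxy)-3-(TBS-oxymethyl)-7-methyl-8-(trimethylsilyl)octa-3,7-dien-1-yl]-5-oxooxolane-2-carboxylate (with its 2R epimer) | C[Si](C)(C)/C=C(/C)CC/C=C(/CO[Si](C)(C)C(C)(C)C)[C@H](O[Si](C)(C)C(C)(C)C)[C@@H](OC(=O)[C@@H](C)CC)[C@H]2CC(=O)O[C@@H]2C(=O)OC(C)(C)C | intermediate
36 | tert-butyl (2S,3R)-3-[(1S,2S,3Z,7Z)-8-iodo-1-{[(2S)-2-methylbutanoyl]oxy}-2-(TBS-oxy)-3-(TBS-oxymethyl)-7-methylocta-3,7-dien-1-yl]-5-oxooxolane-2-carboxylate (with its 2R epimer) | I/C=C(/C)CC/C=C(/CO[Si](C)(C)C(C)(C)C)[C@H](O[Si](C)(C)C(C)(C)C)[C@@H](OC(=O)[C@@H](C)CC)[C@H]2CC(=O)O[C@@H]2C(=O)OC(C)(C)C | intermediate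
37 | trimethylsilyl ester of acid 38 | I/C=C(/C)CC/C=C(/CO[Si](C)(C)C(C)(C)C)[C@H](O[Si](C)(C)C(C)(C)C)[C@@H](OC(=O)[C@@H](C)CC)[C@H]2CC(=O)O[C@@H]2C(=O)O[Si](C)(C)C | intermediate (not isolated)
38 | (2S,3R)-3-[(1S,2S,3Z,7Z)-8-iodo-1-{[(2S)-2-methylbutanoyl]oxy}-2-(TBS-oxy)-3-(TBS-oxymethyl)-7-methylocta-3,7-dien-1-yl]-5-oxooxolane-2-carboxylic acid (with its 2R epimer) | I/C=C(/C)CC/C=C(/CO[Si](C)(C)C(C)(C)C)[C@H](O[Si](C)(C)C(C)(C)C)[C@@H](OC(=O)[C@@H](C)CC)[C@H]2CC(=O)O[C@@H]2C(=O)O | intermediate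
39 | N-hydroxyphthalimide | ON1C(=O)c2ccccc2C1=O | starting material
40 | 1,3-dioxoisoindolin-2-yl ester of acid 38 (cyclisation precursor; with its C6 epimer) | I/C=C(/C)CC/C=C(/CO[Si](C)(C)C(C)(C)C)[C@H](O[Si](C)(C)C(C)(C)C)[C@@H](OC(=O)[C@@H](C)CC)[C@H]1CC(=O)O[C@@H]1C(=O)ON2C(=O)c3ccccc3C2=O | intermediate
41 | (3aS,4S,5S,6Z,10Z,11aR)-5-(TBS-oxy)-6-(TBS-oxymethyl)-10-methyl-2-oxo-2,3,3a,4,5,8,9,11a-octahydrocyclodeca[b]furan-4-yl (2S)-2-methylbutanoate | C1C(=O)O[C@@H]2/C=C(/C)CC/C=C(/CO[Si](C)(C)C(C)(C)C)[C@H](O[Si](C)(C)C(C)(C)C)[C@@H](OC(=O)[C@@H](C)CC)[C@@H]12 | intermediate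
42 | lithium enolate of lactone 41 | C1=C([O-])O[C@@H]2/C=C(/C)CC/C=C(/CO[Si](C)(C)C(C)(C)C)[C@H](O[Si](C)(C)C(C)(C)C)[C@@H](OC(=O)[C@@H](C)CC)[C@@H]12.[Li+] | intermediate (not isolated)
43 | 3-[(dimethylamino)methyl] derivative of 41 (C11 epimers) | CN(C)CC1C(=O)O[C@@H]2/C=C(/C)CC/C=C(/CO[Si](C)(C)C(C)(C)C)[C@H](O[Si](C)(C)C(C)(C)C)[C@@H](OC(=O)[C@@H](C)CC)[C@@H]12 | intermediate (not isolated)
44 | 3-[(trimethylammonio)methyl] iodide from 43 | C[N+](C)(C)CC1C(=O)O[C@@H]2/C=C(/C)CC/C=C(/CO[Si](C)(C)C(C)(C)C)[C@H](O[Si](C)(C)C(C)(C)C)[C@@H](OC(=O)[C@@H](C)CC)[C@@H]12.[I-] | intermediate (not isolated)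
45 | (3aS,4S,5S,6Z,10Z,11aR)-5-(TBS-oxy)-6-(TBS-oxymethyl)-10-methyl-3-methylidene-2-oxo-2,3,3a,4,5,8,9,11a-octahydrocyclodeca[b]furan-4-yl (2S)-2-methylbutanoate | C=C1C(=O)O[C@@H]2/C=C(/C)CC/C=C(/CO[Si](C)(C)C(C)(C)C)[C@H](O[Si](C)(C)C(C)(C)C)[C@@H](OC(=O)[C@@H](C)CC)[C@@H]12 | intermediate
46 | (3aS,4S,5S,6Z,10Z,11aR)-5-hydroxy-6-(hydroxymethyl)-10-methyl-3-methylidene-2-oxo-2,3,3a,4,5,8,9,11a-octahydrocyclodeca[b]furan-4-yl (2S)-2-methylbutanoate | C=C1C(=O)O[C@@H]2/C=C(/C)CC/C=C(/CO)[C@H](O)[C@@H](OC(=O)[C@@H](C)CC)[C@@H]12 | intermediate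
47 | (3aS,4S,5S,6E,10Z,11aR)-6-formyl-5-hydroxy-10-methyl-3-methylidene-2-oxo-2,3,3a,4,5,8,9,11a-octahydrocyclodeca[b]furan-4-yl (2S)-2-methylbutanoate (CNP0168436.1) | C=C1C(=O)O[C@@H]2/C=C(/C)CC/C=C(/C=O)[C@H](O)[C@@H](OC(=O)[C@@H](C)CC)[C@@H]12 | target

**Step count and risks**

Total: 26 steps. Longest linear sequence: 20 steps (steps 1–9, then 16–26, from diethyl L-tartrate). The arm takes 6 steps (10–15).

Steps most likely to fail:

1. Step 23 (ring closure at C5–C6). The C6 radical may be reduced to the C–H lactone or dimerise before it meets the alkenylnickel at the other end of the chain, or the alkenyl iodide may be reduced instead of cyclising. The fallback makes the C5–C6 bond first, intermolecularly, and closes the ring at C9–C10 with known chemistry; it sets out from 22 and 14 and returns at 41. Iodide 22 is hydrolysed (1 M HCl, THF) to (4Z)-5-iodo-4-methylpent-4-enal F1, olefinated with Ph3P=C(Br)CO2Et to ethyl (2Z,6Z)-2-bromo-7-iodo-6-methylhepta-2,6-dienoate F2, reduced with i-Bu2AlH to the dienol F3 and silylated to the iodo-bromo-diene TBS ether F4. Lactone 14 is freed from its tert-butyl ester (Me3SiOTf, 2,6-lutidine) to the lactone acid F5 and coupled with 39 to the redox-active ester F6. Intermolecular nickel-electrocatalytic decarboxylative alkenylation of F6 with F4, the iodide reacting in preference to the more hindered alkenyl bromide, should give the trans-disubstituted lactone F7. H5IO6 unmasks the C9 aldehyde F8, and Nozaki–Hiyama–Kishi macrocyclisation (CrCl2, catalytic NiCl2, DMSO/THF, high dilution) closes the ten-membered ring to the macrocyclic alcohol F9, whose C9 configuration would have to be confirmed. Silylation (t-BuMe2SiOTf) to the bis-silyl ether F10, DDQ cleavage to the C8 alcohol F11 and Steglich esterification with 34 return to 41.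

2. Step 16 (C9–C10 union). The bulky alkenylmagnesium may add outside the chelate (Felkin–Anh face) or the α-alkoxy aldehyde may epimerise, eroding the C9 (or C8) configuration. The fallback replaces substrate control by reagent control; it sets out from 31 as obtained (with its C9 epimer) and returns at 31. The alcohol mixture is oxidised with Dess–Martin periodinane to the enone F12, which is reduced by Corey–Bakshi–Shibata reduction ((S)-2-methyl-CBS-oxazaborolidine, BH3·SMe2, −30 °C). With the alkenyl group acting as the large substituent, the (S)-catalyst should give the 9S alcohol 31.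

3. Step 5 (C7 by cuprate addition). Facial selectivity rests only on the neighbouring C8 stereocenter and could be eroded by the C9/C10 acetonide, giving the C7 epimer. The fallback adds auxiliary control; it sets out from 4 and returns at 8. Alcohol 4 is oxidised as in step 4 and the aldehyde is condensed (LiCl, i-Pr2NEt, MeCN) with diethyl {2-[(4S)-4-benzyl-2-oxo-1,3-oxazolidin-3-yl]-2-oxoethyl}phosphonate to the N-enoyl oxazolidinone F13. Vinylmagnesium bromide with CuBr·SMe2 adds to the magnesium-chelated imide from the face away from the benzyl group, which is the face the substrate itself prefers, to give the imide F14. LiOH/H2O2 removes the auxiliary to give the pentenoic acid F15, and O-tert-butyl-N,N'-diisopropylisourea re-forms the tert-butyl ester 8.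

**Further compounds**

F1 | step 23 | (4Z)-5-iodo-4-methylpent-4-enal | I/C=C(/C)CCC=O
F2 | step 23 | ethyl (2Z,6Z)-2-bromo-7-iodo-6-methylhepta-2,6-dienoate | I/C=C(/C)CC/C=C(/C(=O)OCC)Br
F3 | step 23 | (2Z,6Z)-2-bromo-7-iodo-6-methylhepta-2,6-dien-1-ol | I/C=C(/C)CC/C=C(/CO)Br
F4 | step 23 | {[(2Z,6Z)-2-bromo-7-iodo-6-methylhepta-2,6-dien-1-yl]oxy}(tert-butyl)dimethylsilane | I/C=C(/C)CC/C=C(/CO[Si](C)(C)C(C)(C)C)Br
F5 | step 23 | (2S,3R)-3-{(S)-[(4S)-2,2-dimethyl-1,3-dioxolan-4-yl][(4-methoxyphenyl)methoxy]methyl}-5-oxooxolane-2-carboxylic acid | CC1(C)OC[C@H](O1)[C@@H](OCc2ccc(OC)cc2)[C@H]3CC(=O)O[C@@H]3C(=O)O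
F6 | step 23 | 1,3-dioxoisoindolin-2-yl ester of F5 | CC1(C)OC[C@H](O1)[C@@H](OCc2ccc(OC)cc2)[C@H]3CC(=O)O[C@@H]3C(=O)ON4C(=O)c5ccccc5C4=O
F7 | step 23 | (4S,5R)-5-[(1Z,5Z)-6-bromo-7-(TBS-oxy)-2-methylhepta-1,5-dien-1-yl]-4-{(S)-[(4S)-2,2-dimethyl-1,3-dioxolan-4-yl][(4-methoxyphenyl)methoxy]methyl}oxolan-2-one | CC1(C)OC[C@H](O1)[C@@H](OCc2ccc(OC)cc2)[C@H]3CC(=O)O[C@@H]3/C=C(/C)CC/C=C(/CO[Si](C)(C)C(C)(C)C)Br
F8 | step 23 | (2S)-2-{(2R,3S)-2-[(1Z,5Z)-6-bromo-7-(TBS-oxy)-2-methylhepta-1,5-dien-1-yl]-5-oxooxolan-3-yl}-2-[(4-methoxyphenyl)methoxy]acetaldehyde | O=C[C@@H](OCc1ccc(OC)cc1)[C@H]2CC(=O)O[C@@H]2/C=C(/C)CC/C=C(/CO[Si](C)(C)C(C)(C)C)Br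
F9 | step 23 | (3aS,4S,5S,6Z,10Z,11aR)-5-hydroxy-4-[(4-methoxyphenyl)methoxy]-6-(TBS-oxymethyl)-10-methyl-3a,4,5,8,9,11a-hexahydrocyclodeca[b]furan-2(3H)-one | C1C(=O)O[C@@H]2/C=C(/C)CC/C=C(/CO[Si](C)(C)C(C)(C)C)[C@H](O)[C@@H](OCc3ccc(OC)cc3)[C@@H]12
F10 | step 23 | (3aS,4S,5S,6Z,10Z,11aR)-4-[(4-methoxyphenyl)methoxy]-5-(TBS-oxy)-6-(TBS-oxymethyl)-10-methyl-3a,4,5,8,9,11a-hexahydrocyclodeca[b]furan-2(3H)-one | C1C(=O)O[C@@H]2/C=C(/C)CC/C=C(/CO[Si](C)(C)C(C)(C)C)[C@H](O[Si](C)(C)C(C)(C)C)[C@@H](OCc3ccc(OC)cc3)[C@@H]12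
F11 | step 23 | (3aR,4S,5S,6Z,10Z,11aR)-4-hydroxy-5-(TBS-oxy)-6-(TBS-oxymethyl)-10-methyl-3a,4,5,8,9,11a-hexahydrocyclodeca[b]furan-2(3H)-one | C1C(=O)O[C@@H]2/C=C(/C)CC/C=C(/CO[Si](C)(C)C(C)(C)C)[C@H](O[Si](C)(C)C(C)(C)C)[C@@H](O)[C@@H]12
F12 | step 16 | tert-butyl (2S,3R)-3-[(1S,3Z,7Z)-1-[(4-methoxyphenyl)methoxy]-3-(TBS-oxymethyl)-7-methyl-2-oxo-8-(trimethylsilyl)octa-3,7-dien-1-yl]-5-oxooxolane-2-carboxylate | C[Si](C)(C)/C=C(/C)CC/C=C(/CO[Si](C)(C)C(C)(C)C)C(=O)[C@@H](OCc1ccc(OC)cc1)[C@H]2CC(=O)O[C@@H]2C(=O)OC(C)(C)C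
F13 | step 5 | (4S)-4-benzyl-3-{(2E,4S)-4-[(4S)-2,2-dimethyl-1,3-dioxolan-4-yl]-4-[(4-methoxyphenyl)methoxy]but-2-enoyl}-1,3-oxazolidin-2-one | O=C1OC[C@H](Cc2ccccc2)N1C(=O)/C=C/[C@H](OCc3ccc(OC)cc3)[C@@H]4COC(C)(C)O4
F14 | step 5 | (4S)-4-benzyl-3-[(3R)-3-{(S)-[(4S)-2,2-dimethyl-1,3-dioxolan-4-yl][(4-methoxyphenyl)methoxy]methyl}pent-4-enoyl]-1,3-oxazolidin-2-one | O=C1OC[C@H](Cc2ccccc2)N1C(=O)C[C@H](C=C)[C@H](OCc3ccc(OC)cc3)[C@@H]4COC(C)(C)O4
F15 | step 5 | (3R)-3-{(S)-[(4S)-2,2-dimethyl-1,3-dioxolan-4-yl][(4-methoxyphenyl)methoxy]methyl}pent-4-enoic acid | OC(=O)C[C@H](C=C)[C@H](OCc1ccc(OC)cc1)[C@@H]1COC(C)(C)O1
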